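**Retrosynthetic overview**
1. Target ⇐ oxidative opening (DDQ/H2O) of a 1-aryl-1,3-dihydro-2-benzofuran-4-ol, in which the ortho CHO/ArC=O pair is stored as one cyclic bis-benzylic ether.
2. That phthalan-phenol ⇐ gold-catalysed furan–yne cycloisomerisation of a furfuryl propargyl ether: the phenol ring and the fused dihydrofuran ring form together, the furan O becomes the phenol OH, and the furan 3-prenyl group ends ortho to the aroyl carbon.
3. Furfuryl propargyl ether ⇐ O-propargylation, C3-prenylation and addition of 3-bromo-2-furyllithium to the benzodioxine aldehyde.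
4. Benzodioxine aldehyde ⇐ 2,3-dihydroxy-5-methylbenzaldehyde + (S)-epoxyprenyl nosylate (SN2, then 6-exo epoxide opening with inversion sets the (R) centre); nosylate ⇐ Sharpless epoxidation of prenol.
5. Ring order: the methyl-catechol arene is bought; dioxane ring (step 3); prenyl-phenol ring + dihydrofuran ring in one operation (step 7); dihydrofuran ring opened again (step 8).

Assumption: 2-hydroxy-3-methoxy-5-methylbenzaldehyde is bought as a catalogue compound; the carbinol carbon made in step 4 is carried as both epimers (it ends as the ketone carbon) and is left undefined in the SMILES.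

Shorthand: ArD = (3R)-3-(2-hydroxypropan-2-yl)-7-methyl-2,3-dihydro-1,4-benzodioxin-5-yl, i.e. the group c1cc(C)cc2c1O[C@@H](C(C)(C)O)CO2 bonded through C5.

**Step 1**
Reactants: 1 3-methylbut-2-en-1-ol (prenol)
Product: 3 [(2S)-3,3-dimethyloxiran-2-yl]methyl 3-nitrobenzenesulfonate, via (2S)-3,3-dimethylglycidol 2 (not isolated)
Conditions: Ti(OiPr)4 (5 mol%), L-(+)-DIPT (6 mol%), t-BuOOH (1.1 equiv), 4 Å MS, CH2Cl2, −20 °C; then Et3N, DMAP (cat.), 3-NO2C6H4SO2Cl, −10 °C; recrystallise
Reagents that add atoms: tert-butyl hydroperoxide CC(C)(C)OO; 3-nitrobenzenesulfonyl chloride O=S(=O)(Cl)c1cccc(c1)[N+](=O)[O-]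
Why: Sharpless asymmetric epoxidation with in situ sulfonylation: the Ti/L-(+)-tartrate catalyst delivers oxygen to the face that gives the (2S)-epoxy alcohol (same sense as the (2S,3S)-epoxides from E-allylic alcohols), and the water-soluble glycidol is trapped as its crystalline nosylate, whose recrystallisation raises the ee above 98%.

**Step 2**
Reactants: 4 2-hydroxy-3-methoxy-5-methylbenzaldehyde
Product: 5 2,3-dihydroxy-5-methylbenzaldehyde
Conditions: BBr3 (2.5 equiv), CH2Cl2, −78 → 0 °C; H2O
Reagents that add atoms: none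
Why: BBr3 cleavage of the aryl methyl ether (Lewis-acid demethylation via the aryl borate) leaves the aldehyde untouched; no stereocentre is involved.

**Step 3**
Reactants: 5 2,3-dihydroxy-5-methylbenzaldehyde; 3 [(2S)-3,3-dimethyloxiran-2-yl]methyl 3-nitrobenzenesulfonate
Product: 7 (3R)-3-(2-hydroxypropan-2-yl)-7-methyl-2,3-dihydro-1,4-benzodioxine-5-carbaldehyde (ArD-CHO), via sodium phenoxide epoxy ether 6 (not isolated)
Conditions: NaH (2.1 equiv), DMSO, 20 °C; then 3 (1.0 equiv), 20 → 70 °C; aq. NH4Cl
Reagents that add atoms: none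
Why: Regioselective dianion O-alkylation followed by intramolecular epoxide opening: the non-conjugated 3-phenoxide displaces the nosylate (SN2 at CH2, epoxide centre untouched), then the 2-phenoxide opens the epoxide 6-exo-tet at the secondary carbon with inversion, so the (S)-epoxide carbon becomes the (R)-dioxane carbon and the tertiary alcohol is released.

**Step 4**
Reactants: 8 3-bromofuran; 7 ArD-CHO
Product: 10 (3-bromofuran-2-yl)(ArD)methanol (both carbinol epimers), via 3-bromo-2-lithiofuran 9 (not isolated)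
Conditions: LDA (2.4 equiv), 8 (2.5 equiv), THF, −78 °C; then 7, −78 → −40 °C; aq. NH4Cl
Reagents that add atoms: none
Why: Directed deprotonation of 3-bromofuran at C2 (acidified by Br and the ring O) and 1,2-addition of the furyllithium to the aldehyde (one extra equivalent is consumed by the tertiary OH); the new carbinol centre forms unselectively, which is harmless because it becomes the ketone carbon.

**Step 5**
Reactants: 10 (3-bromofuran-2-yl)(ArD)methanol; 11 1-bromo-3-methylbut-2-ene (prenyl bromide)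
Product: 13 (ArD)[3-(3-methylbut-2-en-1-yl)furan-2-yl]methanol (both carbinol epimers), via trilithio species 12 (not isolated)
Conditions: n-BuLi (3.2 equiv), THF, −78 °C; then 11 (1.5 equiv), −78 → −20 °C; aq. NH4Cl
Reagents that add atoms: none
Why: Bromine–lithium exchange on the dilithium alkoxide and SN2 allylation of the 3-furyllithium with prenyl bromide (aryllithium–allyl halide coupling, as in rosefuran-type syntheses); lithium alkoxides are not alkylated at these temperatures and no stereocentre is touched.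

**Step 6**
Reactants: 13 (ArD)[3-(3-methylbut-2-en-1-yl)furan-2-yl]methanol; 14 3-bromoprop-1-yne (propargyl bromide)
Product: 15 2-[(ArD)(prop-2-yn-1-yloxy)methyl]-3-(3-methylbut-2-en-1-yl)furan (both epimers)
Conditions: NaH (1.1 equiv), THF–DMF 4:1, 0 °C; 14 (1.2 equiv), Bu4NI (cat.), 0 → 20 °C
Reagents that add atoms: none
Why: Williamson ether synthesis: one equivalent of NaH deprotonates the more acidic doubly benzylic (furyl/aryl) secondary alcohol, which is propargylated while the hindered, less acidic tertiary alcohol stays free.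

**Step 7 (key step)**
Reactants: 15 2-[(ArD)(prop-2-yn-1-yloxy)methyl]-3-(3-methylbut-2-en-1-yl)furan
Product: 17 1-(ArD)-7-(3-methylbut-2-en-1-yl)-1,3-dihydro-2-benzofuran-4-ol (both C1 epimers), via arene oxide 16 (not isolated)
Conditions: (Mes3P)AuNTf2 (3 mol%), CH2Cl2, 20 °C
Reagents that add atoms: none
Why: Hashmi gold-catalysed furan–yne phenol synthesis: furan C2=C3 attacks the Au-activated alkyne 5-exo, the cyclopropyl carbenoid opens the furan to a dienal carbenoid that closes to the oxepine/arene oxide 16, and the arene oxide opens toward the better stabilised cation to put OH on the former alkyne CH, so the benzene ring and the fused dihydrofuran ring form in one operation with prenyl ortho to the aryl-bearing carbon; the dioxane stereocentre is remote and untouched.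

**Step 8**
Reactants: 17 1-(ArD)-7-(3-methylbut-2-en-1-yl)-1,3-dihydro-2-benzofuran-4-ol
Product: 19 2-hydroxy-6-[(ArD)carbonyl]-5-(3-methylbut-2-en-1-yl)benzaldehyde (CNP0373866.1), via hydroxymethyl ketone 18 (not isolated)
Conditions: DDQ (2.3 equiv), CH2Cl2–pH 7 buffer 10:1, 0 → 20 °C
Reagents that add atoms: water O
Why: Proposed new method: DDQ first abstracts hydride from C1 (bis-benzylic, α-oxygen, activated by the ortho-alkoxy dioxane ring) and water gives the hemiketal/2-(hydroxymethyl)benzophenone 18, then a second DDQ oxidises the o-hydroxybenzylic CH2–O through the phenol-assisted oxocarbenium, which fragments with the hemiketal OH into aldehyde plus ketone; the closest known reactions are DDQ cleavage of PMB/diarylmethyl ethers and DDQ oxidation of o-hydroxybenzyl alcohols to salicylaldehydes, and the stereocentre is not involved.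

**Compound list**
1 | 3-methylbut-2-en-1-ol (prenol) | CC(C)=CCO | starting material
2 | (2S)-3,3-dimethylglycidol, [(2S)-3,3-dimethyloxiran-2-yl]methanol (not isolated) | CC1(C)O[C@H]1CO | intermediate
3 | [(2S)-3,3-dimethyloxiran-2-yl]methyl 3-nitrobenzenesulfonate | CC1(C)O[C@H]1COS(=O)(=O)c1cccc(c1)[N+](=O)[O-] | intermediate
4 | 2-hydroxy-3-methoxy-5-methylbenzaldehyde | COc1cc(C)cc(C=O)c1O | starting material
5 | 2,3-dihydroxy-5-methylbenzaldehyde | Cc1cc(O)c(O)c(C=O)c1 | intermediate
6 | sodium 2-{[(2S)-3,3-dimethyloxiran-2-yl]methoxy}-6-formyl-4-methylphenolate (not isolated) | [Na+].[O-]c1c(C=O)cc(C)cc1OC[C@@H]1OC1(C)C | intermediate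
7 | (3R)-3-(2-hydroxypropan-2-yl)-7-methyl-2,3-dihydro-1,4-benzodioxine-5-carbaldehyde (ArD-CHO) | O=Cc1cc(C)cc2c1O[C@@H](C(C)(C)O)CO2 | intermediate
8 | 3-bromofuran | Brc1ccoc1 | starting material
9 | 3-bromo-2-lithiofuran (not isolated) | [Li]c1occc1Br | intermediate
10 | (3-bromofuran-2-yl)(ArD)methanol, both carbinol epimers | OC(c1occc1Br)c1cc(C)cc2c1O[C@@H](C(C)(C)O)CO2 | intermediate
11 | 1-bromo-3-methylbut-2-ene (prenyl bromide) | CC(C)=CCBr | starting material
12 | O,O,C3-trilithio derivative of 10 (3-lithiofuran dialkoxide, not isolated) | [Li]OC(c1occc1[Li])c1cc(C)cc2c1O[C@@H](C(C)(C)O[Li])CO2 | intermediate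
13 | (ArD)[3-(3-methylbut-2-en-1-yl)furan-2-yl]methanol, both carbinol epimers | CC(C)=CCc1ccoc1C(O)c1cc(C)cc2c1O[C@@H](C(C)(C)O)CO2 | intermediate
14 | 3-bromoprop-1-yne (propargyl bromide) | C#CCBr | starting material
15 | 2-[(ArD)(prop-2-yn-1-yloxy)methyl]-3-(3-methylbut-2-en-1-yl)furan, both epimers | C#CCOC(c1occc1CC=C(C)C)c1cc(C)cc2c1O[C@@H](C(C)(C)O)CO2 | intermediate
16 | 4,5-epoxy-4,5-dihydro isomer of 17 (arene oxide in equilibrium with its oxepine, not isolated) | CC(C)=CCC1=CC2OC2C2=C1C(c1cc(C)cc3c1O[C@@H](C(C)(C)O)CO3)OC2 | intermediate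
17 | 1-(ArD)-7-(3-methylbut-2-en-1-yl)-1,3-dihydro-2-benzofuran-4-ol, both C1 epimers | CC(C)=CCc1ccc(O)c2COC(c3cc(C)cc4c3O[C@@H](C(C)(C)O)CO4)c12 | intermediate
18 | (ArD)[3-hydroxy-2-(hydroxymethyl)-6-(3-methylbut-2-en-1-yl)phenyl]methanone (open form of the cyclic hemiketal, not isolated) | CC(C)=CCc1ccc(O)c(CO)c1C(=O)c1cc(C)cc2c1O[C@@H](C(C)(C)O)CO2 | intermediate
19 | 2-hydroxy-6-{[(3R)-3-(2-hydroxypropan-2-yl)-7-methyl-2,3-dihydro-1,4-benzodioxin-5-yl]carbonyl}-5-(3-methylbut-2-en-1-yl)benzaldehyde (CNP0373866.1) | CC(C)=CCc1ccc(O)c(C=O)c1C(=O)c1cc(C)cc2c1O[C@@H](C(C)(C)O)CO2 | target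

**Step count and risk**
Total: 8 steps. Longest linear sequence: 7 steps (4 → 5 → 7 → 10 → 13 → 15 → 17 → 19, steps 2–8; the branch through step 1 is equally long).

Most likely to fail, step 7: the cationic gold catalyst may ionise the furyl/aryl carbinyl ether, or the prenyl alkene may intercept the gold carbenoid. The fallback builds the phenol ring by an intermolecular furan Diels–Alder instead and sets out from aldehyde 7. Addition of lithiated 3,3-diethoxyprop-1-yne gives 4,4-diethoxy-1-(ArD)but-2-yn-1-ol F3, and MnO2 oxidises it to the ynone 4,4-diethoxy-1-(ArD)but-2-yn-1-one F4. Cycloaddition of F4 with 2-(3-methylbut-2-en-1-yl)furan F5 (made from furan, n-BuLi and 11) in toluene at 80 °C gives (ArD)[3-(diethoxymethyl)-1-(3-methylbut-2-en-1-yl)-7-oxabicyclo[2.2.1]hepta-2,5-dien-2-yl]methanone F6. The unsubstituted furan α-carbon attacks the ynone β-carbon, so the aroyl carbon sits next to the prenyl-bearing bridgehead. Aqueous TsOH in acetone then opens the oxygen bridge toward the tertiary cation, giving the phenol, and hydrolyses the acetal. This comes back to the route at target 19 and replaces steps 4 to 8.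

Second, step 8: DDQ may attack the free phenol (quinone methide at the prenyl CH2) or over-oxidise a lactol to the phthalide. The fallback masks the phenol and separates the two oxidations, setting out from phenol 17. TBSCl/imidazole gives 1-(ArD)-4-(tert-butyldimethylsilyloxy)-7-(3-methylbut-2-en-1-yl)-1,3-dihydro-2-benzofuran F7. DDQ (1.2 equiv, wet CH2Cl2) then oxidises only C1 to (ArD)[3-(tert-butyldimethylsilyloxy)-2-(hydroxymethyl)-6-(3-methylbut-2-en-1-yl)phenyl]methanone F8. Dess–Martin periodinane gives 2-(tert-butyldimethylsilyloxy)-6-[(ArD)carbonyl]-5-(3-methylbut-2-en-1-yl)benzaldehyde F9, and TBAF/AcOH removes the silyl group to come back at target 19.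

Third, step 5: the trianion may scramble to the 5-lithiofuran or alkylate poorly. The fallback puts the prenyl group on the furan before the aldehyde is met and sets out from 3-bromofuran 8. Br/Li exchange (n-BuLi, THF, −78 °C) and alkylation with 11 give 3-(3-methylbut-2-en-1-yl)furan F1. NBS in DMF at −20 °C brominates C2 next to the alkyl group to give 2-bromo-3-(3-methylbut-2-en-1-yl)furan F2. Br/Li exchange of F2 and addition to aldehyde 7 give carbinol 13 directly, where the route is rejoined; steps 4 and 5 are replaced and no polyanion is needed.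

**Further compounds**
F1 | step 5 | 3-(3-methylbut-2-en-1-yl)furan | CC(C)=CCc1ccoc1
F2 | step 5 | 2-bromo-3-(3-methylbut-2-en-1-yl)furan | CC(C)=CCc1ccoc1Br
F3 | step 7 | 4,4-diethoxy-1-(ArD)but-2-yn-1-ol (both carbinol epimers) | CCOC(OCC)C#CC(O)c1cc(C)cc2c1O[C@@H](C(C)(C)O)CO2
F4 | step 7 | 4,4-diethoxy-1-(ArD)but-2-yn-1-one | CCOC(OCC)C#CC(=O)c1cc(C)cc2c1O[C@@H](C(C)(C)O)CO2
F5 | step 7 | 2-(3-methylbut-2-en-1-yl)furan | CC(C)=CCc1ccco1
F6 | step 7 | (ArD)[3-(diethoxymethyl)-1-(3-methylbut-2-en-1-yl)-7-oxabicyclo[2.2.1]hepta-2,5-dien-2-yl]methanone (bridgehead diastereomers) | CC(C)=CCC12C=CC(O1)C(C(OCC)OCC)=C2C(=O)c1cc(C)cc2c1O[C@@H](C(C)(C)O)CO2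
F7 | step 8 | 1-(ArD)-4-(tert-butyldimethylsilyloxy)-7-(3-methylbut-2-en-1-yl)-1,3-dihydro-2-benzofuran (both C1 epimers) | CC(C)=CCc1ccc(O[Si](C)(C)C(C)(C)C)c2COC(c3cc(C)cc4c3O[C@@H](C(C)(C)O)CO4)c12
F8 | step 8 | (ArD)[3-(tert-butyldimethylsilyloxy)-2-(hydroxymethyl)-6-(3-methylbut-2-en-1-yl)phenyl]methanone | CC(C)=CCc1ccc(O[Si](C)(C)C(C)(C)C)c(CO)c1C(=O)c1cc(C)cc2c1O[C@@H](C(C)(C)O)CO2
F9 | step 8 | 2-(tert-butyldimethylsilyloxy)-6-[(ArD)carbonyl]-5-(3-methylbut-2-en-1-yl)benzaldehyde | CC(C)=CCc1ccc(O[Si](C)(C)C(C)(C)C)c(C=O)c1C(=O)c1cc(C)cc2c1O[C@@H](C(C)(C)O)CO2
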